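The enzyme is what I count here, since the question asks what its charge does to the rate in the flask.

common to all: starting material 0.10 M; enzyme 6.7 × 10⁻⁴ mol%
- epsilon: second substrate 0.25 equiv; run made earlier
- beta: second substrate 0.38 equiv; run made earlier
- flask: second substrate 0.500 equiv

| epsilon: time / d | epsilon: target / % | beta: time / d | beta: target / % |
|---|---|---|---|
| 0.250 | 12 | 0.625 | 34 |
| 0.625 | 36 | 1.25 | 66 |
| 1.25 | 67 | 1.67 | 86 |
| 2.08 | 97 | 2.50 | 99 |
| 3.00 | 102 | 3.00 | 97 |
| 4.00 | 96 | 4.00 | 97 |

(readings scatter by 2 percentage points)

1. apparent order in enzyme when 20% of the starting material are converted (percent change of the rate of making target for one percent more enzyme charged)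

- the numbers in the tables scatter by 2 percentage points (one standard deviation)
- no earlier run changes the charge of enzyme; that part of a forecast is a guess

At 1.25 d the epsilon run reads 67% of target and the beta run 66%, although the beta run has more second substrate, so within the scatter the two runs share one rate. Read from the epsilon run, that rate is 0.536 /d as a fraction of the charge, on average up to that time. Dividing by the loading gives my carried quantity, the turnover count, meaning target made per enzyme charged per day (the turnover frequency): 80000 /d.

Finishing the starting material takes 1.49 × 10⁵ turnovers per enzyme, so the count gives 1.87 d, and the epsilon run reads 97% at 2.08 d. The flask has the same charges of starting material and enzyme as the two runs, but more second substrate than either, so carrying the rate over is my own estimate: I expect the flask to reach 20% conversion after about 0.373 d.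

If more enzyme simply means more sites, each working at this count, the rate follows the charge and the order is 1. I commit to that as a guess, and it is the weak link in the chain.

The forecast also gives 1, noting that “no run varied the enzyme charge”.

The simulation gives 0.79.

    starting material + enzyme ⇌ complex A (K = 310 /M, k = 8000 /M/min)
    complex A → enzyme + target (k = 100 /min)
    second substrate + enzyme ⇌ complex B (K = 8.80 /M, k = 81000 /M/min)
    complex B → enzyme + second product (k = 40.0 /min)
    2 complex A ⇌ resting dimer, settled at all times (K = 6.10 × 10⁵ /M)

In the flask, complex A goes on to target at 1.4 × 10⁵ /d per complex A, faster than my count, so the count asks for 55.6% of the catalyst as complex A, and 57.2% is there at 0.358 d. At that time in the flask the resting dimer, counted as the two catalysts it holds, takes 26.7%; it grows with the square of [complex A] while the other forms grow in proportion, so at fixed substrate concentrations the order in enzyme is one over one plus that share, 0.789, and in a second flask with twice this flask's second substrate the time to that conversion grows by a factor of 1.03, which lowers my count for that second flask to about 77300 /d.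

The readings were computed with constants of no real substance; noise was put on by code.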